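**Retrosynthetic overview**
- Rings: A/E = outer 2,4,6‑trihydroxyphenyl rings, B/D = ether‑bearing phloroglucinol rings, C = central ring, F = 3,4,5‑trihydroxyphenoxy ring. The target comes from its hexadeca‑O‑methyl ether by one global demethylation.
- Ring F is attached last by C–O coupling of 5‑iodo‑1,2,3‑trimethoxybenzene to a ring C phenol; that phenol comes from a benzaldehyde (Dakin) and the aldehyde from a benzonitrile.
- The benzonitrile comes from 2,6‑difluoro‑4‑methoxybenzonitrile (ring C) and two equivalents of one A–B biaryl phenol by double SNAr, which installs A–B and E–D together.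
- Key C–C bond: the A–B biaryl bond, made by intermolecular Michael addition of 1,3,5‑trimethoxybenzene to 2,6‑dibromo‑1,4‑benzoquinone. The bromines then differentiate the two hydroquinone oxygens and are exchanged for OMe.
- No ring is built de novo: ring B/D is re‑aromatised from the quinone first, ring C is attached next, ring F last.

Assumption: the SMILES has no stereodescriptor and the molecule has no stereocentre or stereogenic axis (each biaryl axis carries a symmetric 2,4,6‑trioxygenated ring), so it is achiral and no stereocontrol is needed.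

Shorthand used in names below: ArO = 2,4,6‑trimethoxy‑3‑(2,4,6‑trimethoxyphenyl)phenoxy.

**Step 1**
Reactants: 1 4‑methoxyphenol
Product: 2 2,6‑dibromo‑4‑methoxyphenol
Conditions: Br2 (2.05 equiv), CH2Cl2, 0 °C to rt
Reagents that add atoms: bromine, BrBr
Why: Electrophilic aromatic bromination is directed by the free OH to both of its ortho positions, the para position being blocked by OMe.

**Step 2**
Reactants: 2 2,6‑dibromo‑4‑methoxyphenol
Product: 3 2,6‑dibromo‑1,4‑benzoquinone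
Conditions: (NH4)2Ce(NO3)6 (2.5 equiv), MeCN/H2O (3:1), 0 °C
Reagents that add atoms: water, O
Why: Oxidative demethylation of a para‑methoxyphenol by tetravalent cerium: two one‑electron oxidations give a phenoxonium ion, water adds at C4 and methanol is lost to give the para‑quinone.

**Step 3**
Reactants: 3 2,6‑dibromo‑1,4‑benzoquinone (2.2 equiv), 4 1,3,5‑trimethoxybenzene (1.0 equiv)
Product: 6 2,6‑dibromo‑3‑(2,4,6‑trimethoxyphenyl)benzene‑1,4‑diol, via arylquinone 5 (not isolated)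
Conditions: CF3CO2H (0.5 equiv), CH2Cl2, 0 °C to rt, dark; then aq. Na2S2O4, EtOAc, rt
Reagents that add atoms: none
Why: Acid‑promoted intermolecular Michael addition in which the enol‑ether‑type ring carbon of 4 adds to the only unsubstituted enone β‑carbon (C3) of 3 and the adduct enolises to the biaryl hydroquinone, which excess 3 oxidises to 5 and dithionite returns to 6; no stereocentre forms and the new axis is not stereogenic.

**Step 4**
Reactants: 6 2,6‑dibromo‑3‑(2,4,6‑trimethoxyphenyl)benzene‑1,4‑diol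
Product: 7 2,6‑dibromo‑4‑methoxy‑3‑(2,4,6‑trimethoxyphenyl)phenol
Conditions: t‑BuOK (2.05 equiv), THF/DMF (4:1), 0 °C, Ar; MeI (1.0 equiv), 0 °C; aq. HCl work‑up
Reagents that add atoms: iodomethane, CI
Why: Chemoselective Williamson methylation of the dianion, where the 4‑phenoxide (conjugate acid pKa about 10) is far more nucleophilic and less shielded than the 1‑phenoxide flanked by two bromines (pKa about 7), so the 1‑OH stays free for the later ether bond.

**Step 5**
Reactants: 7 2,6‑dibromo‑4‑methoxy‑3‑(2,4,6‑trimethoxyphenyl)phenol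
Product: 8 2,4,6‑trimethoxy‑3‑(2,4,6‑trimethoxyphenyl)phenol
Conditions: NaOMe (10 equiv, 25% in MeOH), CuI (0.2 equiv), DMF, 110 °C, Ar; then aq. HCl
Reagents that add atoms: sodium methoxide, [Na+].[O-]C
Why: Copper‑catalysed Ullmann‑type methoxylation of both aryl bromides, the classical conversion of 2,6‑dibromophenols into 2,6‑dimethoxyphenols, which tolerates the free phenol.

**Step 6**
Reactants: 8 2,4,6‑trimethoxy‑3‑(2,4,6‑trimethoxyphenyl)phenol (2.3 equiv), 9 2,6‑difluoro‑4‑methoxybenzonitrile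
Product: 11 4‑methoxy‑2,6‑bis(ArO)benzonitrile, via monoether 10 (not isolated)
Conditions: Cs2CO3 (3 equiv), DMSO, 120 °C, N2
Reagents that add atoms: none
Why: Double SNAr in which the small, base‑stable nitrile activates both ortho C–F bonds toward addition–elimination by the hindered, electron‑rich phenoxide of 8 and survives the forcing conditions the second substitution needs.

**Step 7**
Reactants: 11 4‑methoxy‑2,6‑bis(ArO)benzonitrile
Product: 13 4‑methoxy‑2,6‑bis(ArO)benzaldehyde, via aldimine 12 (not isolated)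
Conditions: i‑Bu2AlH (2 equiv), CH2Cl2, −78 to 0 °C; then 1 M aq. HCl, rt
Reagents that add atoms: water, O
Why: Partial reduction of a nitrile, where i‑Bu2AlH delivers one hydride to give an N‑aluminated aldimine that is not reduced further at low temperature and is hydrolysed to the aldehyde on acidic work‑up.

**Step 8**
Reactants: 13 4‑methoxy‑2,6‑bis(ArO)benzaldehyde
Product: 15 4‑methoxy‑2,6‑bis(ArO)phenol, via aryl formate 14 (not isolated)
Conditions: mCPBA (1.2 equiv), CH2Cl2, 0 °C to rt; aq. Na2SO3 wash; then K2CO3 (0.2 equiv), MeOH, rt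
Reagents that add atoms: 3‑chloroperoxybenzoic acid (mCPBA), OOC(=O)c1cccc(Cl)c1
Why: Baeyer–Villiger (Dakin‑type) oxidation in which the 2,4,6‑trioxygenated aryl group migrates in the Criegee intermediate to give the aryl formate, which base‑catalysed methanolysis converts into the phenol.

**Step 9**
Reactants: 15 4‑methoxy‑2,6‑bis(ArO)phenol, 16 5‑iodo‑1,2,3‑trimethoxybenzene (1.5 equiv)
Product: 17 5‑methoxy‑2‑(3,4,5‑trimethoxyphenoxy)‑1,3‑bis(ArO)benzene (hexadeca‑O‑methyl ether of the target)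
Conditions: CuI (0.1 equiv), picolinic acid (0.2 equiv), K3PO4 (2 equiv), DMSO, 90 °C, Ar
Reagents that add atoms: none
Why: Ligand‑accelerated Ullmann diaryl ether coupling, a CuI/picolinic acid system suited to di‑ortho‑substituted phenols, here with an aryl iodide that has no ortho substituent.

**Step 10**
Reactants: 17 5‑methoxy‑2‑(3,4,5‑trimethoxyphenoxy)‑1,3‑bis(ArO)benzene
Product: 18 4‑(3,4,5‑trihydroxyphenoxy)‑3,5‑bis[2,4,6‑trihydroxy‑3‑(2,4,6‑trihydroxyphenyl)phenoxy]phenol (CNP0279880.0)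
Conditions: BBr3 (48 equiv, 1 M in CH2Cl2), CH2Cl2, −78 °C to rt, Ar; then H2O, 0 °C
Reagents that add atoms: none
Why: Lewis‑acid ether cleavage in which BBr3 complexes each methyl ether oxygen and bromide cleaves the O–CH3 bond by SN2, while diaryl ether and biaryl bonds are inert, and hydrolysis of the borates frees all sixteen phenols.

**Compound list**
1 | 4‑methoxyphenol | COc1ccc(O)cc1 | starting material
2 | 2,6‑dibromo‑4‑methoxyphenol | COc1cc(Br)c(O)c(Br)c1 | intermediate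
3 | 2,6‑dibromo‑1,4‑benzoquinone | O=C1C=C(Br)C(=O)C(Br)=C1 | intermediate
4 | 1,3,5‑trimethoxybenzene | COc1cc(OC)cc(OC)c1 | starting material
5 | 2,6‑dibromo‑3‑(2,4,6‑trimethoxyphenyl)cyclohexa‑2,5‑diene‑1,4‑dione (arylquinone) | O=C1C(Br)=CC(=O)C(c2c(OC)cc(OC)cc2OC)=C1Br | intermediate
6 | 2,6‑dibromo‑3‑(2,4,6‑trimethoxyphenyl)benzene‑1,4‑diol | Oc1c(Br)cc(O)c(-c2c(OC)cc(OC)cc2OC)c1Br | intermediate
7 | 2,6‑dibromo‑4‑methoxy‑3‑(2,4,6‑trimethoxyphenyl)phenol | COc1cc(Br)c(O)c(Br)c1-c1c(OC)cc(OC)cc1OC | intermediate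
8 | 2,4,6‑trimethoxy‑3‑(2,4,6‑trimethoxyphenyl)phenol | COc1cc(OC)c(O)c(OC)c1-c1c(OC)cc(OC)cc1OC | intermediate
9 | 2,6‑difluoro‑4‑methoxybenzonitrile | COc1cc(F)c(C#N)c(F)c1 | starting material
10 | 2‑fluoro‑4‑methoxy‑6‑[2,4,6‑trimethoxy‑3‑(2,4,6‑trimethoxyphenyl)phenoxy]benzonitrile (monoether) | COc1cc(F)c(C#N)c(Oc2c(OC)cc(OC)c(-c3c(OC)cc(OC)cc3OC)c2OC)c1 | intermediate
11 | 4‑methoxy‑2,6‑bis[2,4,6‑trimethoxy‑3‑(2,4,6‑trimethoxyphenyl)phenoxy]benzonitrile | COc1cc(Oc2c(OC)cc(OC)c(-c3c(OC)cc(OC)cc3OC)c2OC)c(C#N)c(Oc2c(OC)cc(OC)c(-c3c(OC)cc(OC)cc3OC)c2OC)c1 | intermediate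
12 | {4‑methoxy‑2,6‑bis[2,4,6‑trimethoxy‑3‑(2,4,6‑trimethoxyphenyl)phenoxy]phenyl}methanimine (aldimine) | COc1cc(Oc2c(OC)cc(OC)c(-c3c(OC)cc(OC)cc3OC)c2OC)c(C=N)c(Oc2c(OC)cc(OC)c(-c3c(OC)cc(OC)cc3OC)c2OC)c1 | intermediate
13 | 4‑methoxy‑2,6‑bis[2,4,6‑trimethoxy‑3‑(2,4,6‑trimethoxyphenyl)phenoxy]benzaldehyde | COc1cc(Oc2c(OC)cc(OC)c(-c3c(OC)cc(OC)cc3OC)c2OC)c(C=O)c(Oc2c(OC)cc(OC)c(-c3c(OC)cc(OC)cc3OC)c2OC)c1 | intermediate
14 | 4‑methoxy‑2,6‑bis[2,4,6‑trimethoxy‑3‑(2,4,6‑trimethoxyphenyl)phenoxy]phenyl formate | COc1cc(Oc2c(OC)cc(OC)c(-c3c(OC)cc(OC)cc3OC)c2OC)c(OC=O)c(Oc2c(OC)cc(OC)c(-c3c(OC)cc(OC)cc3OC)c2OC)c1 | intermediate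
15 | 4‑methoxy‑2,6‑bis[2,4,6‑trimethoxy‑3‑(2,4,6‑trimethoxyphenyl)phenoxy]phenol | COc1cc(Oc2c(OC)cc(OC)c(-c3c(OC)cc(OC)cc3OC)c2OC)c(O)c(Oc2c(OC)cc(OC)c(-c3c(OC)cc(OC)cc3OC)c2OC)c1 | intermediate
16 | 5‑iodo‑1,2,3‑trimethoxybenzene | COc1cc(I)cc(OC)c1OC | starting material
17 | 5‑methoxy‑2‑(3,4,5‑trimethoxyphenoxy)‑1,3‑bis[2,4,6‑trimethoxy‑3‑(2,4,6‑trimethoxyphenyl)phenoxy]benzene | COc1cc(Oc2c(OC)cc(OC)c(-c3c(OC)cc(OC)cc3OC)c2OC)c(Oc2cc(OC)c(OC)c(OC)c2)c(Oc2c(OC)cc(OC)c(-c3c(OC)cc(OC)cc3OC)c2OC)c1 | intermediate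
18 | 4‑(3,4,5‑trihydroxyphenoxy)‑3,5‑bis[2,4,6‑trihydroxy‑3‑(2,4,6‑trihydroxyphenyl)phenoxy]phenol | Oc1cc(O)c(-c2c(O)cc(O)c(Oc3cc(O)cc(Oc4c(O)cc(O)c(-c5c(O)cc(O)cc5O)c4O)c3Oc3cc(O)c(O)c(O)c3)c2O)c(O)c1 | target

**Totals**
Total steps: 10. Longest linear sequence: 10 steps (1 to 18); compounds 4, 9 and 16 enter as commercial partners.

**Steps most likely to fail, with fallbacks**

The first is step 3, the Michael arylation of the quinone. The arene may instead displace bromide at C2, add twice, or be lost to redox side reactions. The fallback gives up the quinone and makes the biaryl by cross‑coupling; it sets out from 4, comes back at 8, and so also bypasses steps 4 and 5. Vilsmeier–Haack formylation of 4 (POCl3, DMF) gives 2,4,6‑trimethoxybenzaldehyde F1. Bromination with NBS in MeCN gives 3‑bromo‑2,4,6‑trimethoxybenzaldehyde F2. Suzuki–Miyaura coupling with commercial 2,4,6‑trimethoxyphenylboronic acid (Pd(OAc)2, SPhos, K3PO4, toluene/H2O, 100 °C) gives 2,4,6‑trimethoxy‑3‑(2,4,6‑trimethoxyphenyl)benzaldehyde F3. Oxidation with mCPBA gives 2,4,6‑trimethoxy‑3‑(2,4,6‑trimethoxyphenyl)phenyl formate F4, and K2CO3/MeOH releases 8.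

The second is step 9, the Ullmann coupling of a phenol flanked by two bulky aryloxy groups, which may stall. The fallback is a metal‑free arylation with a diaryliodonium salt, which is much less sensitive to ortho crowding; it sets out from 15 and comes back at 17. Compound 16 is oxidised with mCPBA and TsOH·H2O in MeCN and trapped with 4 to give (3,4,5‑trimethoxyphenyl)(2,4,6‑trimethoxyphenyl)iodonium tosylate F5, in which the 2,4,6‑trimethoxyphenyl group is the non‑transferred ligand. Treating 15 with F5 and K2CO3 in toluene at 50 °C transfers the 3,4,5‑trimethoxyphenyl group to oxygen and gives 17.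

The third is step 10, the sixteen‑fold demethylation. It may stop short, and the free polyphenol is hard to purify and oxidises easily. The fallback isolates the product in protected form; it sets out from 17 and comes back at 18. After the BBr3 treatment and quench, the crude material is acetylated (Ac2O, pyridine, DMAP) to 4‑(3,4,5‑triacetoxyphenoxy)‑3,5‑bis[2,4,6‑triacetoxy‑3‑(2,4,6‑triacetoxyphenyl)phenoxy]phenyl acetate F6. This is purified by chromatography on silica, which removes partly methylated material. Acid‑catalysed methanolysis (HCl generated from AcCl in degassed MeOH, rt, Ar) then gives 18.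

**Further compounds**
F1 | step 3 | 2,4,6‑trimethoxybenzaldehyde | COc1cc(OC)c(C=O)c(OC)c1
F2 | step 3 | 3‑bromo‑2,4,6‑trimethoxybenzaldehyde | COc1cc(OC)c(C=O)c(OC)c1Br
F3 | step 3 | 2,4,6‑trimethoxy‑3‑(2,4,6‑trimethoxyphenyl)benzaldehyde | COc1cc(OC)c(C=O)c(OC)c1-c1c(OC)cc(OC)cc1OC
F4 | step 3 | 2,4,6‑trimethoxy‑3‑(2,4,6‑trimethoxyphenyl)phenyl formate | COc1cc(OC)c(OC=O)c(OC)c1-c1c(OC)cc(OC)cc1OC
F5 | step 9 | (3,4,5‑trimethoxyphenyl)(2,4,6‑trimethoxyphenyl)iodonium tosylate | COc1cc([I+]c2c(OC)cc(OC)cc2OC)cc(OC)c1OC.Cc1ccc(S(=O)(=O)[O-])cc1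
F6 | step 10 | 4‑(3,4,5‑triacetoxyphenoxy)‑3,5‑bis[2,4,6‑triacetoxy‑3‑(2,4,6‑triacetoxyphenyl)phenoxy]phenyl acetate | CC(=O)Oc1cc(OC(C)=O)c(-c2c(OC(C)=O)cc(OC(C)=O)c(Oc3cc(OC(C)=O)cc(Oc4c(OC(C)=O)cc(OC(C)=O)c(-c5c(OC(C)=O)cc(OC(C)=O)cc5OC(C)=O)c4OC(C)=O)c3Oc3cc(OC(C)=O)c(OC(C)=O)c(OC(C)=O)c3)c2OC(C)=O)c(OC(C)=O)c1
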